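**Plan**
- Retrosynthesis: cut the two angelate C–O bonds and the C7–C11 bond (acetone aldol, then dehydration to the C11=C12 alkene). Then open ring B at C8–C9, the acyloin bond, to a ring A hydroxy dialdehyde. Ring A goes back to cyclohex-2-en-1-one by cutting C4–C15, C3–O, C10–C9, C5–C14 and C5–C6.
- Enabling feature: ring B holds an α-ketol. Its ketone carbon C8 ends the unbranched C6–C7–C8 arm on C5; its carbinol carbon C9 sits on ring carbon C10 beside the quaternary C5. A C8 aldehyde can therefore act as acyl-anion donor and a C9 aldehyde as acceptor.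
- Forward: ring A is the cyclohexenone ring, substituted in steps 1–11. Ring B closes in step 12 by carbene-catalysed benzoin reaction. C7 is then alkylated, both hydroxyls are esterified and the tertiary alcohol is dehydrated.
- Stereochemistry: C10 from the chiral copper catalyst; C5 from anti-alkylation of the enolate; C3 from the oxazaborolidine (reagent control); C4 from hydroxyl-directed hydrogenation; C9 from the chair-like ring closure (equatorial OH); C7 from convex-face aldol addition, which is also the stable epimer.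

Key step: step 12

Assumption: the target is read as the cis-fused (10βH) eremophilane 3α,9β-bis(angeloyloxy)-4β,5β-dimethyl-7β-isopropenyl-decalin-8-one; eremophilane numbering is used throughout (ring A = C1–C5, C10; ring B = C5–C10; β = the face of the C5 methyl).

**Step 1**
Reactants: 1 cyclohex-2-en-1-one
Product: 2 2-iodocyclohex-2-en-1-one
Conditions: I2, pyridine, CH2Cl2, 0 °C → rt
Reagents that add atoms: iodine, II
Why: Conjugate addition of pyridine, iodination of the resulting enolate and elimination (α-iodination of an enone by addition–elimination) give the vinyl iodide needed as coupling electrophile.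

**Step 2**
Reactants: 2 2-iodocyclohex-2-en-1-one; 3 allyloxy(tert-butyl)dimethylsilane
Product: 5 2-[3-(tert-butyldimethylsilyloxy)propyl]cyclohex-2-en-1-one, via alkylborane 4 (not isolated)
Conditions: 3, 9-BBN, THF, rt; then 2, PdCl2(dppf) (cat.), AsPh3, Cs2CO3, DMF/THF/H2O, rt
Reagents that add atoms: allyloxy(tert-butyl)dimethylsilane 3, C=CCO[Si](C)(C)C(C)(C)C
Why: Anti-Markovnikov hydroboration of the terminal alkene and B-alkyl Suzuki–Miyaura coupling of the borane with the 2-iodoenone attach the C6–C8 arm to the future C5 without touching the enone.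

**Step 3**
Reactants: 5 2-[3-(tert-butyldimethylsilyloxy)propyl]cyclohex-2-en-1-one; 6 vinylmagnesium bromide; 7 iodomethane
Product: 9 (2S,3R)-2-[3-(tert-butyldimethylsilyloxy)propyl]-2-methyl-3-vinylcyclohexan-1-one, via magnesium enolate 8 (not isolated)
Conditions: 6, Cu(OTf)2 (5 mol %), chiral N-mesityl-N′-(hydroxyalkyl)imidazolinium hexafluorophosphate (carbene precursor, 6 mol %; enantiomer chosen for Si-face attack at C3 of the enone), Et2O, –30 °C; then 7, DMPU, –30 °C → rt
Reagents that add atoms: vinylmagnesium bromide 6, C=C[Mg]Br; iodomethane 7, CI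
Why: Copper-catalysed asymmetric conjugate addition of a Grignard reagent to a 2-alkylcyclohexenone sets C10 under catalyst control, and the tetrasubstituted magnesium enolate is C-methylated anti to the new vinyl group (tandem conjugate addition–enolate alkylation), so that at C5 the methyl is trans and the arm cis to vinyl.

**Step 4**
Reactants: 9 (2S,3R)-2-[3-(tert-butyldimethylsilyloxy)propyl]-2-methyl-3-vinylcyclohexan-1-one
Product: 11 (2S,3S)-2-[3-(tert-butyldimethylsilyloxy)propyl]-3-(hydroxymethyl)-2-methylcyclohexan-1-one, via keto aldehyde 10 (not isolated)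
Conditions: O3, CH2Cl2, –78 °C; PPh3, –78 °C → rt; then LiAlH(OtBu)3, THF, –78 °C
Reagents that add atoms: ozone, [O-][O+]=O
Why: Ozonolysis cleaves the only C=C bond to the C9 aldehyde, which the bulky hydride reduces at low temperature in preference to the ketone flanked by the quaternary carbon, and C10 is not touched.

**Step 5**
Reactants: 11 (2S,3S)-2-[3-(tert-butyldimethylsilyloxy)propyl]-3-(hydroxymethyl)-2-methylcyclohexan-1-one
Product: 12 (2S,3S)-2-[3-(tert-butyldimethylsilyloxy)propyl]-3-[(tert-butyldimethylsilyloxy)methyl]-2-methylcyclohexan-1-one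
Conditions: TBSCl, imidazole, DMF, rt
Reagents that add atoms: tert-butyldimethylsilyl chloride, CC(C)(C)[Si](C)(C)Cl
Why: Silylation of the primary alcohol masks C9–OH and prevents hemiketal formation with the C4 ketone before the olefination.

**Step 6**
Reactants: 12 (2S,3S)-2-[3-(tert-butyldimethylsilyloxy)propyl]-3-[(tert-butyldimethylsilyloxy)methyl]-2-methylcyclohexan-1-one
Product: 13 (1S,2S)-1-[(tert-butyldimethylsilyloxy)methyl]-2-[3-(tert-butyldimethylsilyloxy)propyl]-2-methyl-3-methylidenecyclohexane
Conditions: Ph3PCH3Br, KOtBu, toluene, 80 °C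
Reagents that add atoms: methyltriphenylphosphonium bromide, C[P+](c1ccccc1)(c1ccccc1)c1ccccc1.[Br-]
Why: Wittig methylenation with the unstabilised ylide turns the hindered ketone into the exocyclic alkene that becomes the C4 methyl, and the only enolisable position (C3) carries no stereocentre.

**Step 7**
Reactants: 13 (1S,2S)-1-[(tert-butyldimethylsilyloxy)methyl]-2-[3-(tert-butyldimethylsilyloxy)propyl]-2-methyl-3-methylidenecyclohexane
Product: 15 (3S,4S)-4-[(tert-butyldimethylsilyloxy)methyl]-3-[3-(tert-butyldimethylsilyloxy)propyl]-3-methyl-2-methylidenecyclohexan-1-one, via allylic alcohol 14 (not isolated)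
Conditions: SeO2 (cat.), t-BuOOH, CH2Cl2, rt; then Dess–Martin periodinane, CH2Cl2, rt
Reagents that add atoms: selenium dioxide, O=[Se]=O; tert-butyl hydroperoxide, CC(C)(C)OO
Why: Selenium dioxide allylic oxidation (ene reaction then [2,3]-sigmatropic shift) can only occur at C3, the sole allylic CH2, and the periodinane converts both C3 epimers of the alcohol into one α-methylene ketone, so the configuration of 14 does not matter.

**Step 8**
Reactants: 15 (3S,4S)-4-[(tert-butyldimethylsilyloxy)methyl]-3-[3-(tert-butyldimethylsilyloxy)propyl]-3-methyl-2-methylidenecyclohexan-1-one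
Product: 16 (1R,3S,4S)-4-[(tert-butyldimethylsilyloxy)methyl]-3-[3-(tert-butyldimethylsilyloxy)propyl]-3-methyl-2-methylidenecyclohexan-1-ol
Conditions: (S)-B-methyl-oxazaborolidine from (S)-α,α-diphenylprolinol (20 mol %), catecholborane, toluene, –78 °C
Reagents that add atoms: none
Why: In this Corey–Bakshi–Shibata reduction the methylidene-bearing carbon acts as the large group, so the (S)-catalyst should deliver hydride to the β face and give the (R)-carbinol (3α-OH) under reagent control, and any minor enantiomer carried from step 3 becomes a diastereomer that can be removed by chromatography.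

**Step 9**
Reactants: 16 (1R,3S,4S)-4-[(tert-butyldimethylsilyloxy)methyl]-3-[3-(tert-butyldimethylsilyloxy)propyl]-3-methyl-2-methylidenecyclohexan-1-ol
Product: 17 (1R,2R,3S,4S)-4-[(tert-butyldimethylsilyloxy)methyl]-3-[3-(tert-butyldimethylsilyloxy)propyl]-2,3-dimethylcyclohexan-1-ol
Conditions: H2 (1 atm), [Ir(cod)(PCy3)(py)]PF6 (5 mol %), CH2Cl2, rt
Reagents that add atoms: none
Why: Hydroxyl-directed homogeneous hydrogenation: the iridium cation binds the C3 hydroxyl and adds H2 to the exocyclic alkene from the same (α) face, so the new C4 methyl is trans to the hydroxyl and cis to the C5 methyl.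

**Step 10**
Reactants: 17 (1R,2R,3S,4S)-4-[(tert-butyldimethylsilyloxy)methyl]-3-[3-(tert-butyldimethylsilyloxy)propyl]-2,3-dimethylcyclohexan-1-ol
Product: 18 (1R,2R,3S,4S)-4-(hydroxymethyl)-3-(3-hydroxypropyl)-2,3-dimethylcyclohexan-1-ol
Conditions: HF·pyridine, THF, 0 °C → rt
Reagents that add atoms: none
Why: Fluoride-mediated cleavage of both primary silyl ethers frees the C8 and C9 hydroxyls under conditions that leave the rest of the molecule untouched.

**Step 11**
Reactants: 18 (1R,2R,3S,4S)-4-(hydroxymethyl)-3-(3-hydroxypropyl)-2,3-dimethylcyclohexan-1-ol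
Product: 19 (1S,2R,3R,4R)-4-hydroxy-2,3-dimethyl-2-(3-oxopropyl)cyclohexane-1-carbaldehyde
Conditions: TEMPO (20 mol %), PhI(OAc)2, CH2Cl2, rt
Reagents that add atoms: none
Why: The oxoammonium oxidation (TEMPO with PhI(OAc)2) is selective for primary over secondary alcohols and involves no base, so both arms reach the aldehyde level while the C3 hydroxyl and the epimerisable C10 centre are left alone, and lactol formation between the arms would need a seven-membered ring.

**Step 12**
Reactants: 19 (1S,2R,3R,4R)-4-hydroxy-2,3-dimethyl-2-(3-oxopropyl)cyclohexane-1-carbaldehyde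
Product: 20 3α,9β-dihydroxy-4β,5β-dimethyl-10βH-decalin-8-one
Conditions: 2-(pentafluorophenyl)-6,7-dihydro-5H-pyrrolo[2,1-c][1,2,4]triazol-2-ium tetrafluoroborate (15 mol %), iPr2NEt (15 mol %), toluene, 0 °C → rt
Reagents that add atoms: none
Why: The triazolylidene adds reversibly to both formyl groups, but only the adduct of the unbranched C8 aldehyde is deprotonated at a useful rate to the hydroxy-enamine (acyl-anion equivalent), the C9 formyl group being shielded by ring A and the quaternary C5. This donor attacks the C9 aldehyde, and proton transfer and loss of the carbene leave the ketone at C8 and the hydroxyl at C9; the closest known reaction is the carbene-catalysed intramolecular benzoin (acyloin) cyclisation of 1,6-dialdehydes to 2-hydroxycyclohexanones. Ring B closes in the 6-exo-trig mode through a chair in which the C5 arm is equatorial and the C10 formyl group axial on ring A, which can only give the cis-fused decalin. The new C9 centre is set by the substrate: the developing C9–O bond takes the equatorial (β) position, hydrogen-bonded to the enaminol OH, because the axial alternative is syn-axial to C4, and reversibility of the addition funnels material to the same, more stable epimer. The step needs donor/acceptor selectivity, which rests on the steric difference between a CH2–CHO and a neopentyl-type ring CHO, and it needs C10 to keep its configuration, which rests on using only a catalytic amount of hindered amine at 0 °C. The free C3 hydroxyl is a spectator, and the absence of hydroxide or alkoxide keeps intramolecular aldol condensation of the C8 aldehyde in check.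

**Step 13**
Reactants: 20 3α,9β-dihydroxy-4β,5β-dimethyl-10βH-decalin-8-one
Product: 21 4β,5β-dimethyl-3α,9β-bis(triethylsilyloxy)-10βH-decalin-8-one
Conditions: Et3SiOTf, 2,6-lutidine, CH2Cl2, –78 → 0 °C
Reagents that add atoms: triethylsilyl trifluoromethanesulfonate, CC[Si](CC)(CC)OS(=O)(=O)C(F)(F)F
Why: Silylation of both secondary hydroxyls with the silyl triflate and a hindered pyridine base protects them for the enolate chemistry and makes C9 too hindered to be deprotonated.

**Step 14**
Reactants: 21 4β,5β-dimethyl-3α,9β-bis(triethylsilyloxy)-10βH-decalin-8-one; 22 acetone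
Product: 24 7β-(2-hydroxypropan-2-yl)-4β,5β-dimethyl-3α,9β-bis(triethylsilyloxy)-10βH-decalin-8-one, via lithium enolate 23 (not isolated)
Conditions: LiN(iPr)2, THF, –78 °C; then 22, –78 °C; AcOH quench at –78 °C
Reagents that add atoms: acetone 22, CC(C)=O
Why: Kinetic deprotonation takes place at the C7 methylene and not at the hindered, silyloxy-bearing C9, and the enolate adds to acetone (aldol addition) from the convex β face of the cis-decalin, giving the equatorial 7β side chain, which is also the more stable epimer; the cold quench forestalls retro-aldol cleavage.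

**Step 15**
Reactants: 24 7β-(2-hydroxypropan-2-yl)-4β,5β-dimethyl-3α,9β-bis(triethylsilyloxy)-10βH-decalin-8-one
Product: 25 3α,9β-dihydroxy-7β-(2-hydroxypropan-2-yl)-4β,5β-dimethyl-10βH-decalin-8-one
Conditions: HF·pyridine, THF/pyridine, 0 °C
Reagents that add atoms: none
Why: Mildly acidic fluoride removes both triethylsilyl ethers without forming the alkoxide that would trigger retro-aldol cleavage of the tertiary β-hydroxy ketone.

**Step 16**
Reactants: 25 3α,9β-dihydroxy-7β-(2-hydroxypropan-2-yl)-4β,5β-dimethyl-10βH-decalin-8-one; 26 angelic acid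
Product: 28 3α,9β-bis(angeloyloxy)-7β-(2-hydroxypropan-2-yl)-4β,5β-dimethyl-10βH-decalin-8-one, via mixed anhydride 27 (not isolated)
Conditions: 26, 2,4,6-trichlorobenzoyl chloride, Et3N, toluene, rt; then 25, 75 °C
Reagents that add atoms: angelic acid 26, C/C=C(/C)C(=O)O
Why: Acylation of the two secondary hydroxyls by the mixed anhydride of angelic and 2,4,6-trichlorobenzoic acid (Yamaguchi-type esterification without nucleophilic catalyst) keeps the Z geometry of the acid, and the tertiary hydroxyl is too hindered to react.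

**Step 17**
Reactants: 28 3α,9β-bis(angeloyloxy)-7β-(2-hydroxypropan-2-yl)-4β,5β-dimethyl-10βH-decalin-8-one
Product: 29 3α,9β-bis(angeloyloxy)-7β-isopropenyl-4β,5β-dimethyl-10βH-decalin-8-one
Conditions: SOCl2, pyridine, –20 → 0 °C
Reagents that add atoms: none
Why: Dehydration of the tertiary alcohol through its chlorosulfite (E2 with pyridine) should remove one of the six methyl hydrogens in preference to the single C7–H, giving the isopropenyl group under non-equilibrating conditions that neither isomerise the angelates nor move the double bond into conjugation.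

**Compound list**
1 | cyclohex-2-en-1-one | O=C1C=CCCC1 | starting material
2 | 2-iodocyclohex-2-en-1-one | O=C1CCCC=C1I | intermediate
3 | allyloxy(tert-butyl)dimethylsilane | C=CCO[Si](C)(C)C(C)(C)C | starting material
4 | 9-[3-(tert-butyldimethylsilyloxy)propyl]-9-borabicyclo[3.3.1]nonane (not isolated) | CC(C)(C)[Si](C)(C)OCCCB1C2CCCC1CCC2 | intermediate
5 | 2-[3-(tert-butyldimethylsilyloxy)propyl]cyclohex-2-en-1-one | O=C1CCCC=C1CCCO[Si](C)(C)C(C)(C)C | intermediate
6 | vinylmagnesium bromide | C=C[Mg]Br | starting material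
7 | iodomethane | CI | starting material
8 | bromomagnesium (3R)-2-[3-(tert-butyldimethylsilyloxy)propyl]-3-vinylcyclohex-1-en-1-olate (not isolated) | C=C[C@H]1CCCC(O[Mg]Br)=C1CCCO[Si](C)(C)C(C)(C)C | intermediate
9 | (2S,3R)-2-[3-(tert-butyldimethylsilyloxy)propyl]-2-methyl-3-vinylcyclohexan-1-one (methyl trans to vinyl) | CC(C)(C)[Si](C)(C)OCCC[C@@]1(C)[C@H](CCCC1=O)C=C | intermediate
10 | (1S,2S)-2-[3-(tert-butyldimethylsilyloxy)propyl]-2-methyl-3-oxocyclohexane-1-carbaldehyde (not isolated) | CC(C)(C)[Si](C)(C)OCCC[C@@]1(C)[C@H](CCCC1=O)C=O | intermediate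
11 | (2S,3S)-2-[3-(tert-butyldimethylsilyloxy)propyl]-3-(hydroxymethyl)-2-methylcyclohexan-1-one | CC(C)(C)[Si](C)(C)OCCC[C@@]1(C)[C@H](CCCC1=O)CO | intermediate
12 | (2S,3S)-2-[3-(tert-butyldimethylsilyloxy)propyl]-3-[(tert-butyldimethylsilyloxy)methyl]-2-methylcyclohexan-1-one | CC(C)(C)[Si](C)(C)OCCC[C@@]1(C)[C@H](CCCC1=O)CO[Si](C)(C)C(C)(C)C | intermediate
13 | (1S,2S)-1-[(tert-butyldimethylsilyloxy)methyl]-2-[3-(tert-butyldimethylsilyloxy)propyl]-2-methyl-3-methylidenecyclohexane | CC(C)(C)[Si](C)(C)OCCC[C@@]1(C)[C@H](CCCC1=C)CO[Si](C)(C)C(C)(C)C | intermediate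
14 | (3S,4S)-4-[(tert-butyldimethylsilyloxy)methyl]-3-[3-(tert-butyldimethylsilyloxy)propyl]-3-methyl-2-methylidenecyclohexan-1-ol, both C1 epimers (not isolated) | CC(C)(C)[Si](C)(C)OCCC[C@@]1(C)[C@H](CCC(O)C1=C)CO[Si](C)(C)C(C)(C)C | intermediate
15 | (3S,4S)-4-[(tert-butyldimethylsilyloxy)methyl]-3-[3-(tert-butyldimethylsilyloxy)propyl]-3-methyl-2-methylidenecyclohexan-1-one | CC(C)(C)[Si](C)(C)OCCC[C@@]1(C)[C@H](CCC(=O)C1=C)CO[Si](C)(C)C(C)(C)C | intermediate
16 | (1R,3S,4S)-4-[(tert-butyldimethylsilyloxy)methyl]-3-[3-(tert-butyldimethylsilyloxy)propyl]-3-methyl-2-methylidenecyclohexan-1-ol | CC(C)(C)[Si](C)(C)OCCC[C@@]1(C)[C@H](CC[C@@H](O)C1=C)CO[Si](C)(C)C(C)(C)C | intermediate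
17 | (1R,2R,3S,4S)-4-[(tert-butyldimethylsilyloxy)methyl]-3-[3-(tert-butyldimethylsilyloxy)propyl]-2,3-dimethylcyclohexan-1-ol | CC(C)(C)[Si](C)(C)OCCC[C@@]1(C)[C@H](CC[C@@H](O)[C@@H]1C)CO[Si](C)(C)C(C)(C)C | intermediate
18 | (1R,2R,3S,4S)-4-(hydroxymethyl)-3-(3-hydroxypropyl)-2,3-dimethylcyclohexan-1-ol | OCCC[C@@]1(C)[C@H](CC[C@@H](O)[C@@H]1C)CO | intermediate
19 | (1S,2R,3R,4R)-4-hydroxy-2,3-dimethyl-2-(3-oxopropyl)cyclohexane-1-carbaldehyde (formyl cis to the oxopropyl arm) | O=CCC[C@@]1(C)[C@H](CC[C@@H](O)[C@@H]1C)C=O | intermediate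
20 | 3α,9β-dihydroxy-4β,5β-dimethyl-10βH-decalin-8-one (cis-fused; eremophilane numbering) | C1C[C@@]2(C)[C@H](CC[C@@H](O)[C@@H]2C)[C@@H](O)C1=O | intermediate
21 | 4β,5β-dimethyl-3α,9β-bis(triethylsilyloxy)-10βH-decalin-8-one | C1C[C@@]2(C)[C@H](CC[C@@H](O[Si](CC)(CC)CC)[C@@H]2C)[C@@H](O[Si](CC)(CC)CC)C1=O | intermediate
22 | acetone | CC(C)=O | starting material
23 | lithium 7-en-8-olate of 21 (not isolated) | [Li]OC1=CC[C@@]2(C)[C@H](CC[C@@H](O[Si](CC)(CC)CC)[C@@H]2C)[C@H]1O[Si](CC)(CC)CC | intermediate
24 | 7β-(2-hydroxypropan-2-yl)-4β,5β-dimethyl-3α,9β-bis(triethylsilyloxy)-10βH-decalin-8-one | CC(C)(O)[C@H]1C[C@@]2(C)[C@H](CC[C@@H](O[Si](CC)(CC)CC)[C@@H]2C)[C@@H](O[Si](CC)(CC)CC)C1=O | intermediate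
25 | 3α,9β-dihydroxy-7β-(2-hydroxypropan-2-yl)-4β,5β-dimethyl-10βH-decalin-8-one | CC(C)(O)[C@H]1C[C@@]2(C)[C@H](CC[C@@H](O)[C@@H]2C)[C@@H](O)C1=O | intermediate
26 | angelic acid, (Z)-2-methylbut-2-enoic acid | C/C=C(/C)C(=O)O | starting material
27 | angelic 2,4,6-trichlorobenzoic anhydride (not isolated) | C/C=C(/C)C(=O)OC(=O)c1c(Cl)cc(Cl)cc1Cl | intermediate
28 | 3α,9β-bis(angeloyloxy)-7β-(2-hydroxypropan-2-yl)-4β,5β-dimethyl-10βH-decalin-8-one | CC(C)(O)[C@H]1C[C@@]2(C)[C@H](CC[C@@H](OC(=O)/C(C)=C\C)[C@@H]2C)[C@@H](OC(=O)/C(C)=C\C)C1=O | intermediate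
29 | 3α,9β-bis(angeloyloxy)-7β-isopropenyl-4β,5β-dimethyl-10βH-decalin-8-one (CNP0174755.1) | C=C(C)[C@H]1C[C@@]2(C)[C@H](CC[C@@H](OC(=O)/C(C)=C\C)[C@@H]2C)[C@@H](OC(=O)/C(C)=C\C)C1=O | target

**Step count**
Total steps: 17. Longest linear sequence: 17 steps (1 → 29); all other components enter as commercial reagents.

**Steps most likely to fail**

1. Step 12. The carbene may form its donor at the hindered C9 aldehyde (reversed ketol), the amine may epimerise C10 before ring closure, or the C8 aldehyde may undergo intramolecular aldol condensation. Fallback: starting from 19, reductive ketyl–aldehyde coupling with SmI2 (THF, t-BuOH, –78 °C) needs no base and should close ring B as the cis-8β,9β-diol, 3α,8β,9β-trihydroxy-4β,5β-dimethyl-10βH-decalin F1. Treatment with Bu2SnO should give the dibutylstannylene acetal of the vicinal diol F2. Brominolysis of F2 (N-bromosuccinimide or Br2) oxidises the axial, less hindered C8 hydroxyl and leaves the C9 carbinol, which returns the route at 20.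

2. Step 3. Enantiofacial discrimination may erode with the sp2-hybridised Grignard reagent, and C-methylation of the hindered magnesium enolate may be incomplete. Fallback: starting from 5, C9 is introduced as an sp3 hydroxymethyl synthon, the nucleophile class for which this copper catalysis is established. The Grignard reagent (isopropoxydimethylsilyl)methylmagnesium chloride F3, made from the commercial chloromethylsilane, is added under the same catalyst. This gives the chloromagnesium enolate F4, which is methylated with 7 to (2S,3S)-2-[3-(tert-butyldimethylsilyloxy)propyl]-3-{[isopropoxy(dimethyl)silyl]methyl}-2-methylcyclohexan-1-one F5. Tamao oxidation of the C–Si bond (H2O2, KF, KHCO3, THF/MeOH) then gives 11 directly, so the route is rejoined at 11 and the ozonolysis is not needed.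

3. Step 17. Elimination may go toward C7 and give the conjugated isopropylidene ketone, or chloride may substitute the tertiary centre. Fallback: starting from 21, the isopropenyl group is attached as such. Lithium enolate 23 (formed with LiN(SiMe3)2) is coupled with 2-bromopropene under palladium catalysis (Pd2(dba)3, P(tBu)3; ketone α-alkenylation) to give 7β-isopropenyl-4β,5β-dimethyl-3α,9β-bis(triethylsilyloxy)-10βH-decalin-8-one F6. HF·pyridine gives 3α,9β-dihydroxy-7β-isopropenyl-4β,5β-dimethyl-10βH-decalin-8-one F7. F7 is esterified with 27 as in step 16, which rejoins the route at 29.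

**Further compounds**
F1 | step 12 | 3α,8β,9β-trihydroxy-4β,5β-dimethyl-10βH-decalin | C1C[C@@]2(C)[C@H](CC[C@@H](O)[C@@H]2C)[C@@H](O)[C@H]1O
F2 | step 12 | 8,9-O-dibutylstannylene acetal of F1 (not isolated) | C1C[C@@]2(C)[C@H](CC[C@@H](O)[C@@H]2C)[C@H]3O[Sn](CCCC)(CCCC)O[C@@H]13
F3 | step 3 | (isopropoxydimethylsilyl)methylmagnesium chloride | CC(C)O[Si](C)(C)C[Mg]Cl
F4 | step 3 | chloromagnesium (3S)-2-[3-(tert-butyldimethylsilyloxy)propyl]-3-{[isopropoxy(dimethyl)silyl]methyl}cyclohex-1-en-1-olate (not isolated) | CC(C)O[Si](C)(C)C[C@H]1CCCC(O[Mg]Cl)=C1CCCO[Si](C)(C)C(C)(C)C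
F5 | step 3 | (2S,3S)-2-[3-(tert-butyldimethylsilyloxy)propyl]-3-{[isopropoxy(dimethyl)silyl]methyl}-2-methylcyclohexan-1-one | CC(C)(C)[Si](C)(C)OCCC[C@@]1(C)[C@H](CCCC1=O)C[Si](C)(C)OC(C)C
F6 | step 17 | 7β-isopropenyl-4β,5β-dimethyl-3α,9β-bis(triethylsilyloxy)-10βH-decalin-8-one | C=C(C)[C@H]1C[C@@]2(C)[C@H](CC[C@@H](O[Si](CC)(CC)CC)[C@@H]2C)[C@@H](O[Si](CC)(CC)CC)C1=O
F7 | step 17 | 3α,9β-dihydroxy-7β-isopropenyl-4β,5β-dimethyl-10βH-decalin-8-one | C=C(C)[C@H]1C[C@@]2(C)[C@H](CC[C@@H](O)[C@@H]2C)[C@@H](O)C1=O
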